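**Plan**

1. Numbering (halimane): ring A = C1–C5 and C10 with C1=C10; ring B = C5–C10; C4 carries CH3 and the carboxyl C18; C8 carries CH3; C9 carries CH3 and the chain C11–C15 (C13=C14, O on C15).
2. Cuts: the propionate O–acyl bond; C12–C13 (B-alkyl Suzuki coupling to an E-configured enol triflate); C2–C3 and C4–C5 together (Diels–Alder); C10–C1 (vinylation of an enol triflate); C9–C11 and C8–CH3 (conjugate addition/aldol on 2-methylcyclohex-2-en-1-one).
3. Forward: ring B is made first with C8 and C9; ring A then closes in one [4+2] between the ring-B diene C5=C10–C1=C2 and methacrolein (C3=C4); the chain is coupled on and acylated last.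
4. Enabling feature: in ring A the C1=C10 double bond lies 3,4 to the carboxyl-bearing C4 (C18–C4–C5–C10=C1), which is the cyclohex-3-ene-1-carbonyl retron. Because C10 is shared with ring B, the diene is simply a 1-vinylcyclohexene and the dienophile is a methacrylic unit.
5. Stereochemistry: C8 by Cu-catalysed asymmetric conjugate addition; C9 relayed from C8 (aldol trans to the C8 methyl); C4 and C5 formed together in the Diels–Alder step (the catalyst fixes the enal face and so C4, the exo topology ties C5 to C4); C13=C14 (E) from the geometry of the enol triflate.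

Key step: step 5

Remark (assumption): the antipodes of the conjugate-addition ligand and of the Diels–Alder catalyst are specified by the sense of induction they must deliver (stated in steps 1 and 5), since the route depends on that sense and not on the ligand descriptor.

**Step 1**
Reactants: 1 2-methylcyclohex-2-en-1-one; 2 acetaldehyde
Product: 4 (2R,3R)-2-(1-hydroxyethyl)-2,3-dimethylcyclohexan-1-one (carbinol epimers), via dimethylaluminium enolate 3 (not isolated)
Conditions: Me3Al, CuTC (cat.), chiral phosphoramidite (cat., antipode giving 3R), Et2O, −30 °C; then 2, −78 → −40 °C; aq. Rochelle salt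
Reagents that add atoms: trimethylaluminium C[Al](C)C
Why: Copper-catalysed asymmetric conjugate addition sets C8, and the tetrasubstituted aluminium enolate then undergoes aldol addition to acetaldehyde on the face anti to the pseudoaxial C8 methyl (A1,2 strain), which sets quaternary C9 with the two methyl groups cis; the carbinol centre is removed in step 2.

**Step 2**
Reactants: 4 (2R,3R)-2-(1-hydroxyethyl)-2,3-dimethylcyclohexan-1-one
Product: 6 (2S,3R)-2-ethenyl-2,3-dimethylcyclohexan-1-one, via sulfamate ester 5 (not isolated)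
Conditions: methyl N-(triethylammoniosulfonyl)carbamate (Burgess reagent), PhMe, 25 → 70 °C
Reagents that add atoms: none
Why: Syn-elimination (Ei) of the sulfamate of a secondary alcohol (Burgess dehydration) can only take a hydrogen from the methyl group because C9 is quaternary, so the vinyl group should form without touching C8 or C9.

**Step 3**
Reactants: 6 (2S,3R)-2-ethenyl-2,3-dimethylcyclohexan-1-one
Product: 8 (5R,6S)-6-ethenyl-5,6-dimethylcyclohex-1-en-1-yl trifluoromethanesulfonate, via potassium enolate 7 (not isolated)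
Conditions: KHMDS, THF, −78 °C; PhNTf2, −78 → 0 °C
Reagents that add atoms: N-phenylbis(trifluoromethanesulfonimide) O=S(=O)(N(c1ccccc1)S(=O)(=O)C(F)(F)F)C(F)(F)F
Why: Enolisation is possible only toward C5 because C9 is quaternary, and O-sulfonylation of the enolate gives the enol triflate regiospecifically (enol triflate formation).

**Step 4**
Reactants: 8 (5R,6S)-6-ethenyl-5,6-dimethylcyclohex-1-en-1-yl trifluoromethanesulfonate
Product: 9 (5R,6S)-1,6-diethenyl-5,6-dimethylcyclohex-1-ene
Conditions: tributyl(vinyl)stannane, Pd(PPh3)4 (cat.), LiCl, THF, 65 °C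
Reagents that add atoms: tributyl(vinyl)stannane C=C[Sn](CCCC)(CCCC)CCCC
Why: Stille coupling of an alkenyl triflate with a vinylstannane installs C1=C2 on C10 and gives the conjugated diene C5=C10–C1=C2 without touching a stereocentre.

**Step 5**
Reactants: 9 (5R,6S)-1,6-diethenyl-5,6-dimethylcyclohex-1-ene; 10 methacrolein
Product: 11 (1S,5S,6R,8aS)-5-ethenyl-1,5,6-trimethyl-1,2,3,5,6,7,8,8a-octahydronaphthalene-1-carbaldehyde
Conditions: 10 (excess), o-tolyl-oxazaborolidinium triflimide from the CBS oxazaborolidine and Tf2NH (cat., antipode that leaves the Cα-Re face of bound 10 open), CH2Cl2, −78 → −40 °C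
Reagents that add atoms: none
Why: Concerted but asynchronous normal-demand [4+2] between the s-cis diene C5=C10–C1=C2 and methacrolein bound s-trans to the cationic boron Lewis acid, the C2–C3 bond between the two unhindered CH2 termini leading and the hindered C4–C5 bond following; the closest known reaction types are the oxazaborolidinium-catalysed enantioselective Diels–Alder reaction of 2-substituted acroleins and the exo-selective Lewis-acid Diels–Alder reaction of α-methyl enals with 1-vinylcyclohexenes that carry a quaternary carbon next to the diene. Ring A (C1–C5, C10) closes by suprafacial [4+2] cycloaddition, which by necessity leaves the double bond at C1=C10. C4 is controlled by the catalyst, which exposes the Cα-Re face of the enal, and C5 follows from C4 through the exo transition state (formyl exo, the small α-methyl endo under C10), which puts CHO cis to H5 and the new C4–C5 bond on the diene face syn to the C9 methyl group. Regiochemistry (C4 to the ring terminus C5) follows the 1-alkyl ("ortho") preference of 1-vinylcyclohexenes and is reinforced by the enal β-carbon bonding first to the unhindered terminus C2. Facial selectivity with respect to C8/C9 is left to the catalyst, because the two C9 substituents (CH3 and CH=CH2) are close in size and should give the diene little bias of its own; the isolated C9 vinyl group is not conjugated and should not take part.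

**Step 6**
Reactants: 11 (1S,5S,6R,8aS)-5-ethenyl-1,5,6-trimethyl-1,2,3,5,6,7,8,8a-octahydronaphthalene-1-carbaldehyde
Product: 12 (1S,5S,6R,8aS)-5-ethenyl-1,5,6-trimethyl-1,2,3,5,6,7,8,8a-octahydronaphthalene-1-carboxylic acid
Conditions: NaClO2, NaH2PO4, 2-methylbut-2-ene, t-BuOH/H2O, 0 °C → rt
Reagents that add atoms: sodium chlorite [Na+].[O-]Cl=O
Why: Pinnick oxidation converts the non-enolisable neopentyl aldehyde into the acid without epimerisation, the alkene scavenger protecting the C=C bonds from HOCl.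

**Step 7**
Reactants: 13 ethyl 3-oxobutanoate (ethyl acetoacetate)
Product: 14 ethyl (2E)-3-{[(trifluoromethyl)sulfonyl]oxy}but-2-enoate
Conditions: Tf2O, aq. Me4NOH, PhMe, 0 °C
Reagents that add atoms: trifluoromethanesulfonic anhydride O=S(=O)(OS(=O)(=O)C(F)(F)F)C(F)(F)F
Why: O-triflation of the non-chelated (tetramethylammonium) enolate of a β-keto ester under two-phase conditions should give the E enol triflate (OTf trans to CO2Et), which fixes the later C13=C14 geometry.

**Step 8**
Reactants: 14 ethyl (2E)-3-{[(trifluoromethyl)sulfonyl]oxy}but-2-enoate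
Product: 15 (2E)-4-hydroxybut-2-en-2-yl trifluoromethanesulfonate
Conditions: DIBAL-H, CH2Cl2, −78 °C; aq. Rochelle salt
Reagents that add atoms: none
Why: 1,2-Reduction of the enoate with DIBAL-H at low temperature gives the allylic alcohol, with the alkenyl triflate and the E geometry retained.

**Step 9**
Reactants: 12 (1S,5S,6R,8aS)-5-ethenyl-1,5,6-trimethyl-1,2,3,5,6,7,8,8a-octahydronaphthalene-1-carboxylic acid; 15 (2E)-4-hydroxybut-2-en-2-yl trifluoromethanesulfonate
Product: 17 (1S,5S,6R,8aS)-5-[(3E)-5-hydroxy-3-methylpent-3-en-1-yl]-1,5,6-trimethyl-1,2,3,5,6,7,8,8a-octahydronaphthalene-1-carboxylic acid (ent-halimic acid), via B-alkyl-9-BBN adduct 16 (not isolated)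
Conditions: 9-BBN-H (excess), THF, 0 °C → rt; then 15, PdCl2(dppf) (cat.), AsPh3, aq. K3PO4, DMF, rt → 50 °C
Reagents that add atoms: none
Why: Anti-Markovnikov hydroboration of the monosubstituted vinyl group with 9-BBN (the trisubstituted ring alkene is inert and the carboxyl only consumes one hydride), followed by B-alkyl Suzuki–Miyaura coupling with the alkenyl triflate, forms C12–C13 with retention of the E geometry.

**Step 10**
Reactants: 17 ent-halimic acid
Product: 18 (1S,5S,6R,8aS)-1,5,6-trimethyl-5-[(3E)-3-methyl-5-(propanoyloxy)pent-3-en-1-yl]-1,2,3,5,6,7,8,8a-octahydronaphthalene-1-carboxylic acid (target)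
Conditions: (EtCO)2O, pyridine, DMAP (cat.), CH2Cl2, 0 °C; aq. NaHCO3/THF work-up
Reagents that add atoms: propanoic anhydride CCC(=O)OC(=O)CC
Why: DMAP-catalysed acylation esterifies the primary allylic alcohol, and any mixed anhydride formed at the hindered tertiary carboxyl should be hydrolysed on bicarbonate work-up.

**Compound list**

1 | 2-methylcyclohex-2-en-1-one | CC1=CCCCC1=O | starting material
2 | acetaldehyde | CC=O | starting material
3 | dimethylaluminium (3R)-2,3-dimethylcyclohex-1-en-1-olate | CC1=C(O[Al](C)C)CCC[C@H]1C | intermediate (not isolated)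
4 | (2R,3R)-2-(1-hydroxyethyl)-2,3-dimethylcyclohexan-1-one (carbinol epimers) | CC(O)[C@]1(C)C(=O)CCC[C@H]1C | intermediate
5 | 1-[(1R,2R)-1,2-dimethyl-6-oxocyclohexyl]ethyl N-(methoxycarbonyl)sulfamate (present as its triethylammonium salt) | COC(=O)NS(=O)(=O)OC(C)[C@]1(C)C(=O)CCC[C@H]1C | intermediate (not isolated)
6 | (2S,3R)-2-ethenyl-2,3-dimethylcyclohexan-1-one | C=C[C@]1(C)C(=O)CCC[C@H]1C | intermediate
7 | potassium (5R,6S)-6-ethenyl-5,6-dimethylcyclohex-1-en-1-olate | C=C[C@]1(C)C([O-])=CCC[C@H]1C.[K+] | intermediate (not isolated)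
8 | (5R,6S)-6-ethenyl-5,6-dimethylcyclohex-1-en-1-yl trifluoromethanesulfonate | C=C[C@]1(C)C(OS(=O)(=O)C(F)(F)F)=CCC[C@H]1C | intermediate
9 | (5R,6S)-1,6-diethenyl-5,6-dimethylcyclohex-1-ene | C=C[C@]1(C)C(C=C)=CCC[C@H]1C | intermediate
10 | methacrolein (2-methylprop-2-enal) | CC(=C)C=O | starting material
11 | (1S,5S,6R,8aS)-5-ethenyl-1,5,6-trimethyl-1,2,3,5,6,7,8,8a-octahydronaphthalene-1-carbaldehyde | C=C[C@]1(C)C2=CCC[C@](C)(C=O)[C@H]2CC[C@H]1C | intermediate
12 | (1S,5S,6R,8aS)-5-ethenyl-1,5,6-trimethyl-1,2,3,5,6,7,8,8a-octahydronaphthalene-1-carboxylic acid | C=C[C@]1(C)C2=CCC[C@](C)(C(=O)O)[C@H]2CC[C@H]1C | intermediate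
13 | ethyl 3-oxobutanoate | CCOC(=O)CC(C)=O | starting material
14 | ethyl (2E)-3-{[(trifluoromethyl)sulfonyl]oxy}but-2-enoate | CCOC(=O)/C=C(\C)OS(=O)(=O)C(F)(F)F | intermediate
15 | (2E)-4-hydroxybut-2-en-2-yl trifluoromethanesulfonate | OC/C=C(\C)OS(=O)(=O)C(F)(F)F | intermediate
16 | B-alkyl-9-BBN adduct of 12 (carboxyl as its 9-BBN carboxylate) | B1(C2CCCC1CCC2)CC[C@]3(C)C4=CCC[C@](C)(C(=O)OB5C6CCCC5CCC6)[C@H]4CC[C@H]3C | intermediate (not isolated)
17 | (1S,5S,6R,8aS)-5-[(3E)-5-hydroxy-3-methylpent-3-en-1-yl]-1,5,6-trimethyl-1,2,3,5,6,7,8,8a-octahydronaphthalene-1-carboxylic acid (ent-halimic acid) | OC/C=C(\C)CC[C@]1(C)C2=CCC[C@](C)(C(=O)O)[C@H]2CC[C@H]1C | intermediate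
18 | (1S,5S,6R,8aS)-1,5,6-trimethyl-5-[(3E)-3-methyl-5-(propanoyloxy)pent-3-en-1-yl]-1,2,3,5,6,7,8,8a-octahydronaphthalene-1-carboxylic acid | CCC(=O)OC/C=C(\C)CC[C@]1(C)C2=CCC[C@](C)(C(=O)O)[C@H]2CC[C@H]1C | target

**Step count and risks**

Total step count: 10. Longest linear sequence: 8 (steps 1, 2, 3, 4, 5, 6, 9, 10); steps 7 and 8 make the coupling partner.

Steps most likely to fail:

Step 5. The process at risk is loss of exo and π-facial discrimination if the preference of the catalyst and the small intrinsic bias of the chiral diene oppose each other, or competing regiochemistry of the cycloaddition. The fallback replaces the cycloaddition by relay of chirality from a carbinol at C1. It sets out from 8 and returns at 12.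
- Nozaki–Hiyama–Kishi coupling of 8 with 3-[(4-methoxyphenyl)methoxy]propanal (CrCl2, cat. NiCl2, DMF) should give the allylic alcohol 1-[(5R,6S)-6-ethenyl-5,6-dimethylcyclohex-1-en-1-yl]-3-[(4-methoxyphenyl)methoxy]propan-1-ol F1 as C1 epimers.
- Dess–Martin oxidation should give the enone 1-[(5R,6S)-6-ethenyl-5,6-dimethylcyclohex-1-en-1-yl]-3-[(4-methoxyphenyl)methoxy]propan-1-one F2.
- Reduction with (R)-Me-CBS and catecholborane should give the single carbinol (1S)-1-[(5R,6S)-6-ethenyl-5,6-dimethylcyclohex-1-en-1-yl]-3-[(4-methoxyphenyl)methoxy]propan-1-ol F3.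
- Johnson–Claisen rearrangement with triethyl orthopropionate (cat. EtCO2H, 140 °C) should transfer the C1 configuration suprafacially to C5 and give ethyl 2-[(1R,2E,3S,4R)-3-ethenyl-2-{3-[(4-methoxyphenyl)methoxy]propylidene}-3,4-dimethylcyclohexyl]propanoate F4. The chain on C1 is forced cis to C5 by A1,2 strain with quaternary C9.
- DDQ should remove the PMB group to give ethyl 2-[(1R,2E,3S,4R)-3-ethenyl-2-(3-hydroxypropylidene)-3,4-dimethylcyclohexyl]propanoate F5.
- I2/PPh3/imidazole should give ethyl 2-[(1R,2E,3S,4R)-3-ethenyl-2-(3-iodopropylidene)-3,4-dimethylcyclohexyl]propanoate F6.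
- LDA (THF/DMPU, −78 → 0 °C) should close ring A by intramolecular ester-enolate alkylation to ethyl (1S,5S,6R,8aS)-5-ethenyl-1,5,6-trimethyl-1,2,3,5,6,7,8,8a-octahydronaphthalene-1-carboxylate F7. C4 is set by A1,3 strain: H5 eclipses the enolate, the tethered electrophile adds from the C10 side, and CO2Et ends cis to H5.
- Saponification of the hindered ester (KOH, ethylene glycol, 150 °C) should give 12.

Step 1. The process at risk is incomplete or reversible aldol capture of the hindered aluminium enolate, methyl transfer from residual Me3Al to the aldehyde, or erosion of the trans selectivity. The fallback uses a vinyl cation equivalent by Michael addition and sulfoxide elimination. It sets out from 1 and returns at 6, replacing steps 1 and 2.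
- The same conjugate addition is quenched with TMSOTf/Et3N to give trimethyl{[(3R)-2,3-dimethylcyclohex-1-en-1-yl]oxy}silane F8.
- MeLi (THF) regenerates the lithium enolate, which should add to phenyl vinyl sulfoxide (−78 → −20 °C) trans to the C8 methyl group and give (2S,3R)-2-[2-(benzenesulfinyl)ethyl]-2,3-dimethylcyclohexan-1-one F9.
- Thermolysis (PhMe, 110 °C, CaCO3) should eliminate benzenesulfenic acid and give 6.

Step 9. The process at risk is consumption or reduction of the free carboxyl by the borane, and sluggish transmetallation or protodeboronation of the boron carboxylate. The fallback attaches the side chain before ring A exists, so that no carboxyl is present during the boron chemistry. It sets out from 8 and returns at 18.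
- Hydroboration of the vinyl group of 8 with 9-BBN and B-alkyl Suzuki coupling with the activated enol triflate 14 (PdCl2(dppf), K3PO4; the hindered ring triflate should react more slowly) should give ethyl (2E)-5-[(1S,6R)-1,6-dimethyl-2-{[(trifluoromethyl)sulfonyl]oxy}cyclohex-2-en-1-yl]-3-methylpent-2-enoate F10.
- Stille vinylation as in step 4 should give ethyl (2E)-5-[(1S,6R)-2-ethenyl-1,6-dimethylcyclohex-2-en-1-yl]-3-methylpent-2-enoate F11.
- DIBAL-H (−78 °C) should give (2E)-5-[(1S,6R)-2-ethenyl-1,6-dimethylcyclohex-2-en-1-yl]-3-methylpent-2-en-1-ol F12.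
- Propanoic anhydride/pyridine should give (2E)-5-[(1S,6R)-2-ethenyl-1,6-dimethylcyclohex-2-en-1-yl]-3-methylpent-2-en-1-yl propanoate F13.
- The Diels–Alder reaction of step 5 with 10 should give (2E)-5-[(1S,2R,4aS,5S)-5-formyl-1,2,5-trimethyl-1,2,3,4,4a,5,6,7-octahydronaphthalen-1-yl]-3-methylpent-2-en-1-yl propanoate F14.
- Pinnick oxidation as in step 6 should give 18.

**Further compounds**

F1 | step 5 | 1-[(5R,6S)-6-ethenyl-5,6-dimethylcyclohex-1-en-1-yl]-3-[(4-methoxyphenyl)methoxy]propan-1-ol (C1 epimers) | C=C[C@]1(C)C(C(O)CCOCc2ccc(OC)cc2)=CCC[C@H]1C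
F2 | step 5 | 1-[(5R,6S)-6-ethenyl-5,6-dimethylcyclohex-1-en-1-yl]-3-[(4-methoxyphenyl)methoxy]propan-1-one | C=C[C@]1(C)C(C(=O)CCOCc2ccc(OC)cc2)=CCC[C@H]1C
F3 | step 5 | (1S)-1-[(5R,6S)-6-ethenyl-5,6-dimethylcyclohex-1-en-1-yl]-3-[(4-methoxyphenyl)methoxy]propan-1-ol | C=C[C@]1(C)C([C@@H](O)CCOCc2ccc(OC)cc2)=CCC[C@H]1C
F4 | step 5 | ethyl 2-[(1R,2E,3S,4R)-3-ethenyl-2-{3-[(4-methoxyphenyl)methoxy]propylidene}-3,4-dimethylcyclohexyl]propanoate (epimers at the ester α-carbon) | C=C[C@]1(C)/C(=C/CCOCc2ccc(OC)cc2)[C@@H](C(C)C(=O)OCC)CC[C@H]1C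
F5 | step 5 | ethyl 2-[(1R,2E,3S,4R)-3-ethenyl-2-(3-hydroxypropylidene)-3,4-dimethylcyclohexyl]propanoate | C=C[C@]1(C)/C(=C/CCO)[C@@H](C(C)C(=O)OCC)CC[C@H]1C
F6 | step 5 | ethyl 2-[(1R,2E,3S,4R)-3-ethenyl-2-(3-iodopropylidene)-3,4-dimethylcyclohexyl]propanoate | C=C[C@]1(C)/C(=C/CCI)[C@@H](C(C)C(=O)OCC)CC[C@H]1C
F7 | step 5 | ethyl (1S,5S,6R,8aS)-5-ethenyl-1,5,6-trimethyl-1,2,3,5,6,7,8,8a-octahydronaphthalene-1-carboxylate | C=C[C@]1(C)C2=CCC[C@](C)(C(=O)OCC)[C@H]2CC[C@H]1C
F8 | step 1 | trimethyl{[(3R)-2,3-dimethylcyclohex-1-en-1-yl]oxy}silane | CC1=C(O[Si](C)(C)C)CCC[C@H]1C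
F9 | step 1 | (2S,3R)-2-[2-(benzenesulfinyl)ethyl]-2,3-dimethylcyclohexan-1-one (sulfoxide epimers) | O=S(CC[C@]1(C)C(=O)CCC[C@H]1C)c1ccccc1
F10 | step 9 | ethyl (2E)-5-[(1S,6R)-1,6-dimethyl-2-{[(trifluoromethyl)sulfonyl]oxy}cyclohex-2-en-1-yl]-3-methylpent-2-enoate | CCOC(=O)/C=C(\C)CC[C@]1(C)C(OS(=O)(=O)C(F)(F)F)=CCC[C@H]1C
F11 | step 9 | ethyl (2E)-5-[(1S,6R)-2-ethenyl-1,6-dimethylcyclohex-2-en-1-yl]-3-methylpent-2-enoate | CCOC(=O)/C=C(\C)CC[C@]1(C)C(C=C)=CCC[C@H]1C
F12 | step 9 | (2E)-5-[(1S,6R)-2-ethenyl-1,6-dimethylcyclohex-2-en-1-yl]-3-methylpent-2-en-1-ol | OC/C=C(\C)CC[C@]1(C)C(C=C)=CCC[C@H]1C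
F13 | step 9 | (2E)-5-[(1S,6R)-2-ethenyl-1,6-dimethylcyclohex-2-en-1-yl]-3-methylpent-2-en-1-yl propanoate | CCC(=O)OC/C=C(\C)CC[C@]1(C)C(C=C)=CCC[C@H]1C
F14 | step 9 | (2E)-5-[(1S,2R,4aS,5S)-5-formyl-1,2,5-trimethyl-1,2,3,4,4a,5,6,7-octahydronaphthalen-1-yl]-3-methylpent-2-en-1-yl propanoate | CCC(=O)OC/C=C(\C)CC[C@]1(C)C2=CCC[C@](C)(C=O)[C@H]2CC[C@H]1C
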